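## The problem

Compound 11 is an achiral, constitutionally symmetric ether: two identical benzene rings joined through a CH2–O–CH2 bridge. Each ring carries, in fixed order, the CH2O arm (C1), Br (C2), Br (C3), OH (C4), OH (C5) and a single H (C6). The difficulty is therefore regiochemical. Five contiguous substituents must be placed without relying on the competing directing effects of a catechol, two halogens and a benzylic carbon.

The target has no stereocentre. The four that arise on the way (in 9) are fixed pairwise by the cis geometry of a two-carbon building block. They do not control one another across the ether bridge and are erased on aromatisation.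

Three functions will not survive rough treatment:
- The free catechols are oxidised to o-quinones by air once base is present.
- The benzylic ether is para to the C4 hydroxyl, so acid, base, heat or alcohol solvents can expel one half as a quinone methide.
- The four aryl C–Br bonds exclude hydrogenolysis, dissolving metals and late organometallic steps.

The ring atoms divide naturally. C3–C2–C1–C6 is a diene unit carrying Br, Br, the CH2O arm and H. C4–C5 is a two-carbon unit with both oxygens, a masked cis-enediol. A 2,3-dibromo-4-(alkoxymethyl)thiophene 1,1-dioxide has exactly the substitution of that diene, and its sulfur leaves as SO2. Because the molecule is a symmetric dimer, both rings can be closed in one operation on a symmetric bis-diene.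

## Retrosynthesis

**11 from 10.** The four O–H bonds are traced back to two cyclic aryl carbonates (cleavage of the acyl C–O bonds of bis(catechol carbonate) 10). Methyl ethers would need a boron trihalide, which also cleaves the benzylic ether. Benzyl ethers would need hydrogenolysis, which removes bromine. An acetonide would need strong acid. The carbonate is what the ring-forming step delivers anyway, and it comes off in neutral water. The skeleton is unchanged, but the two most fragile functions are absent from every earlier step. The forward reaction must spare the para-hydroxybenzyl ether, so it is run at neutral pH without alcohol solvent.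

**10 from 9.** Two hydrogens are added back to C4 and C5 of each ring, giving the bis(cis-dihydrocatechol carbonate) 9. Staying aromatic would force the substituents to be introduced by substitution chemistry. Dropping to the dihydro level exposes a cyclohexa-1,3-diene flanked by a cis-dioxygenated sp3 pair, the retron for a diene plus enediol combination. The forward step needs an oxidant that removes hydride from carbon without ionising the allylic C–O bonds.

**9 from 6 and 7 (through 8).** In each ring the bonds C3–C4 and C5–C6 are cut. The alternative division, with the oxygens on the diene and the bromines on the 2π partner, would need a 1,2-dibromoalkene as dienophile and an unstable dioxygenated diene. The chosen cut puts both oxygens on commercial vinylene carbonate 7 and leaves a diene that is the carbon frame of a thiophene. As its 1,1-dioxide the diene is electron-poor enough to accept 7, and the sulfur bridge of cycloadduct 8 leaves as SO2. This removes two rings, four C–C bonds and all four stereocentres, and leads to the symmetric bis-sulfone 6. The forward reaction must favour cross-cycloaddition over self-dimerisation of the diene.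

**6 from 5.** The four S=O bonds are removed to give the bis(thienylmethyl) ether 5, a stable aromatic compound. Oxidation is placed immediately before the cycloaddition because the dioxide is the only reactive, base-sensitive intermediate. Oxidising earlier, at the stage of aldehyde 4, would destroy the formyl group and would force the ether to be made on a base-sensitive sulfone. The forward step needs a peracid strong enough for a halogen-deactivated sulfur.

**5 from 4.** The ether C–O bond is cut so that both halves come from the same aldehyde 4 by reductive homo-etherification. A Williamson coupling would need an alcohol and a halide, two more steps, and is held in reserve. The forward step needs silane reduction to stop at the ether, which the electron-poor ring favours.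

**4 from 3.** The C5–Br bond is cut to give 4-bromothiophene-3-carbaldehyde 3. Bromination is placed at the aldehyde stage on purpose. The formyl group deactivates C2 and the bromine at C4 activates C5, so both direct to the same carbon. After etherification the CH2OR group would direct to C2 instead.

**3 from 1 (through 2).** The C–CHO bond is cut, leading to commercial 3,4-dibromothiophene 1. A single bromine–lithium exchange (giving 2) desymmetrises it, and formylation installs the future benzylic carbon.

## Roads not taken

**Alternative 1:** The cut is made on the intact arene at C1–CH2 and C2–Br.
- Forward key step: the iodoaryl triflate A1 undergoes iodine–magnesium exchange and loses triflate to give the aryne A2. The silylmethyl Grignard reagent A3 adds at C1, the carbon remote from the C3 bromine. The arylmagnesium left at C2 is quenched with an electrophilic bromine donor to give the benzylsilane A4.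
- Merits: one C–C and one C–Br bond form in a single flask. The regiochemistry follows from the distortion of the aryne by the adjacent bromine. The ring never leaves the aromatic state, so there is no dehydrogenation and no sensitive diene.
- Weak points: A1 is itself a hexasubstituted benzene whose halogens must first be placed by substitution chemistry, so the regiochemical problem is moved, not removed. The 2-bromoarylmagnesium intermediate can expel magnesium bromide and form a second aryne. Each ring must be made separately. The C–Si bond then has to be oxidised to the benzylic alcohol A5, the ether A6 assembled, and four O-methyl groups removed with a boron trihalide that also cleaves benzylic ethers.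
- Comparison: this road is better in staying aromatic throughout and in being modular enough for unsymmetrical analogues. The chosen plan sets against it the closure of both rings in one step from one symmetric intermediate, a shorter sequence, and a neutral final unmasking.

**Alternative 2:** The cut is at the two C–O bonds of C4 and C5.
- Forward key step: whole cells expressing toluene dioxygenase add dioxygen across the double bond next to the halogens of 1,2-dibromobenzene A7 to give the cis-dihydrodiol A8. Dehydrogenation would then give 3,4-dibromocatechol A9.
- Merits: one aqueous step from a cheap arene gives a compound with both bromines and both oxygens in the correct mutual positions, without protecting groups. This oxygenation is shorter and more certain than the four steps needed here to reach 6.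
- Weak points: A8 is formed as a single enantiomer although 11 has no stereocentre, so that selectivity is wasted. A8 and A9 lack the C1 carbon. It would have to be introduced into the oxidation-prone A9 by electrophilic substitution at the position para to one hydroxyl and flanked by bromine, in competition with the open ortho position. The ether would then have to be assembled from a para-hydroxybenzyl alcohol that self-condenses without control. A fermentation facility is required.
- Comparison: this road passes through the same kind of dihydrocatechol and shares the aromatisation problem of the chosen plan. The chosen plan sets against it a carbon arm and ether bridge that are in place before the ring is formed, and purely chemical operations.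

**Alternative 3:** The cut is at the four C–Br bonds.
- Forward key step: the divanillyl ether A10 is treated with four equivalents of Br2 in NaOAc-buffered acetic acid. The first bromine enters ortho to the phenol (C3) and the second para to the methoxy group (C2), giving A11.
- Merits: it is the shortest road, starts from vanillin-derived material, stays aromatic and involves no reactive intermediate.
- Weak points: C1 is para to the free phenol, so ipso attack by bromine can expel the benzylic carbon, and HBr can cleave the ether through a quinone methide. The buffer only moderates this. The second bromination must choose C2 over C6. Two aryl methyl ethers must finally be cleaved in the presence of a benzylic ether that is more labile to the Lewis acids involved than the methyl ethers themselves.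
- Comparison: in step count this road is clearly better, and if both the bromination and the demethylation held it would be the better synthesis. The chosen plan sets against it positional certainty (every substituent is located by the connectivity of diene and dienophile, not by directing effects) and an unmasking in neutral water.

Key step: step 5

Assumption: 8 and 9 are formed and carried on as mixtures of the meso and the racemic C2-symmetric diastereomers (one is drawn in each case); since 11 has no stereocentre, nothing depends on their proportion.

## Route

Step 1
Reactants: 1 3,4-dibromothiophene
Product: 3 4-bromothiophene-3-carbaldehyde, via (4-bromothiophen-3-yl)lithium 2 (not isolated)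
Conditions: n-BuLi (1.0 equiv), Et2O, −78 °C; DMF, −78 °C to rt; H2O
Reagents that add atoms: N,N-dimethylformamide, CN(C)C=O
Why: Bromine–lithium exchange on one of the two equivalent C–Br bonds is fast at −78 °C and the 3-thienyllithium 2 is stable in ether at that temperature; formylation with DMF through the hemiaminal alkoxide gives 3 on aqueous work-up.

Step 2
Reactants: 3 4-bromothiophene-3-carbaldehyde
Product: 4 4,5-dibromothiophene-3-carbaldehyde
Conditions: Br2 (1.1 equiv), AcOH, rt to 50 °C
Reagents that add atoms: bromine, BrBr
Why: Electrophilic aromatic bromination; C5 is the α-position ortho to the bromine at C4 and is not conjugated with the formyl group, whereas C2 is deactivated by the adjacent carbonyl, so both substituents direct to C5.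

Step 3
Reactants: 4 4,5-dibromothiophene-3-carbaldehyde (two molecules)
Product: 5 bis[(4,5-dibromothiophen-3-yl)methyl] ether
Conditions: Et3SiH (1.2 equiv), TMSOTf (5 mol%), CH2Cl2, 0 °C to rt
Reagents that add atoms: none
Why: Reductive homo-etherification of an aldehyde: silane reduction gives the silyl ether of the carbinol, which condenses with a second aldehyde under silyl triflate catalysis to an oxocarbenium ion that a second hydride reduces to the symmetric ether; the electron-poor dibromothienyl group disfavours the cation needed for over-reduction to the methyl compound.

Step 4
Reactants: 5 bis[(4,5-dibromothiophen-3-yl)methyl] ether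
Product: 6 bis[(4,5-dibromo-1,1-dioxothiophen-3-yl)methyl] ether
Conditions: (CF3CO)2O, H2O2 (35% aq.), CH2Cl2, 0 °C to rt; product used without storage
Reagents that add atoms: hydrogen peroxide, OO (oxygen delivered through trifluoroperacetic acid, OOC(=O)C(F)(F)F, formed in the flask from trifluoroacetic anhydride, O=C(OC(=O)C(F)(F)F)C(F)(F)F)
Why: Peracid oxidation of thiophene sulfur to the sulfone; trifluoroperacetic acid is electrophilic enough for halogen-deactivated thiophenes, the intermediate S-oxide is oxidised faster than the thiophene and does not accumulate, and the dialkyl ether is inert; three substituents on each ring slow the self-cycloaddition typical of less substituted thiophene dioxides.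

Step 5
Reactants: 6 bis[(4,5-dibromo-1,1-dioxothiophen-3-yl)methyl] ether; 7 vinylene carbonate (1,3-dioxol-2-one)
Product: 9 bis[(6,7-dibromo-2-oxo-3a,7a-dihydro-1,3-benzodioxol-5-yl)methyl] ether (cis ring fusions; diastereomer mixture), via bridged bis-sulfone cycloadduct 8 (not isolated)
Conditions: 7 (10 equiv), BHT (2 mol%), PhMe, 110 °C, N2 sweep (−SO2); excess 7 removed in vacuo
Reagents that add atoms: none
Why: Each electron-poor 2,3-dibromothiophene 1,1-dioxide ring of 6 is the 4π partner and the enediol carbonate 7 the 2π partner in a concerted, suprafacial inverse-demand Diels–Alder reaction that forms C3–C4 and C5–C6 (target numbering) at the two α-carbons of the sulfone; the 7-thiabicyclo[2.2.1]heptene 7,7-dioxide units of 8 do not survive the reaction temperature and lose SO2 in a cheletropic step, leaving the cyclohexa-1,3-dienes of 9. The closest known reaction type is the cycloaddition of halogenated thiophene 1,1-dioxides with alkenes followed by SO2 extrusion, together with the addition of vinylene carbonate to electron-poor dienes such as halogenated cyclopentadienes, cyclopentadienones and 2-pyrones. Each of the two six-membered carbocycles closes by intermolecular [4+2] cycloaddition, four ring atoms coming from the sulfone and two from 7, and is then freed from its one-atom sulfur bridge. The two new stereocentres of each ring are the carbons of 7; they are cis because the Z-alkene adds suprafacially, and endo and exo approach give the same cis fusion once the bridge is gone. The relative configuration between the two rings is not controlled and need not be, since step 6 removes all four centres. Regiochemistry does not arise because 7 is symmetric; the selectivity needed is cross-cycloaddition over self-dimerisation of the diene, secured by the three substituents on each sulfone ring (one unhindered α-CH only), by the excess of 7 and by the three-atom tether, which is too short for one ring to add across the other. The product diene carries bromine at one terminus, is electron-poor and should not take up a second molecule of 7 at a comparable rate.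

Step 6
Reactants: 9 bis[(6,7-dibromo-2-oxo-3a,7a-dihydro-1,3-benzodioxol-5-yl)methyl] ether
Product: 10 bis[(6,7-dibromo-2-oxo-1,3-benzodioxol-5-yl)methyl] ether
Conditions: DDQ (2.4 equiv), PhCl, 90 °C; filtration from the hydroquinone
Reagents that add atoms: none
Why: Quinone dehydrogenation: DDQ abstracts hydride from an allylic, oxygen-bearing CH of each cyclohexa-1,3-diene and the cyclohexadienyl cation loses the neighbouring proton, the gain of aromaticity driving an otherwise electron-poor substrate; the neutral carbonate avoids the dehydration to monophenols that free cis-dihydrodiols undergo, and the bromine- and carbonate-deactivated arenes protect the benzylic ether CH2 from DDQ.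

Step 7
Reactants: 10 bis[(6,7-dibromo-2-oxo-1,3-benzodioxol-5-yl)methyl] ether
Product: 11 bis(2,3-dibromo-4,5-dihydroxybenzyl) ether
Conditions: THF–aq. NaH2PO4/Na2HPO4 buffer (pH 7), degassed, rt, Ar
Reagents that add atoms: none
Why: Hydrolysis of an aryl cyclic carbonate: the strained, phenoxide-releasing 1,3-benzodioxol-2-one is attacked by water at the carbonyl under general-base catalysis by the buffer and loses CO2; neutral pH, exclusion of air and absence of alcohols spare the catechols (o-quinone formation) and the para-hydroxybenzyl ether (quinone methide exchange).

## Compound list

1 | 3,4-dibromothiophene | Brc1cscc1Br | starting material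
2 | (4-bromothiophen-3-yl)lithium | [Li]c1cscc1Br | intermediate
3 | 4-bromothiophene-3-carbaldehyde | O=Cc1cscc1Br | intermediate
4 | 4,5-dibromothiophene-3-carbaldehyde | O=Cc1csc(Br)c1Br | intermediate
5 | bis[(4,5-dibromothiophen-3-yl)methyl] ether | Brc1scc(COCc2csc(Br)c2Br)c1Br | intermediate
6 | bis[(4,5-dibromo-1,1-dioxothiophen-3-yl)methyl] ether | O=S1(=O)C=C(COCC2=CS(=O)(=O)C(Br)=C2Br)C(Br)=C1Br | intermediate
7 | vinylene carbonate (1,3-dioxol-2-one) | O=C1OC=CO1 | starting material
8 | bis{[1,6-dibromo-2,3-(carbonyldioxy)-7,7-dioxo-7-thiabicyclo[2.2.1]hept-5-en-5-yl]methyl} ether (bridged bis-sulfone cycloadduct; carbonate endo, one diastereomer drawn) | O=C1O[C@H]2[C@@H](O1)[C@@]3(Br)C(Br)=C(COCC4=C(Br)[C@]5(Br)[C@@H]6OC(=O)O[C@@H]6[C@H]4S5(=O)=O)[C@@H]2S3(=O)=O | intermediate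
9 | bis[(6,7-dibromo-2-oxo-3a,7a-dihydro-1,3-benzodioxol-5-yl)methyl] ether (cis ring fusions, one diastereomer drawn) | O=C1O[C@H]2C=C(COCC3=C[C@H]4OC(=O)O[C@H]4C(Br)=C3Br)C(Br)=C(Br)[C@H]2O1 | intermediate
10 | bis[(6,7-dibromo-2-oxo-1,3-benzodioxol-5-yl)methyl] ether | O=C1Oc2cc(COCc3cc4OC(=O)Oc4c(Br)c3Br)c(Br)c(Br)c2O1 | intermediate
11 | bis(2,3-dibromo-4,5-dihydroxybenzyl) ether | Oc1cc(COCc2cc(O)c(O)c(Br)c2Br)c(Br)c(Br)c1O | target

## Step count and risk

Total steps: 7. Longest linear sequence: 7 steps (1 to 11); 7 enters at step 5.

**Step 5 (key step).**
- What may go wrong: self-cycloaddition and oligomerisation of the bis-diene 6, with one sulfone ring serving as 2π partner towards another molecule, may outrun the slow addition of the weakly nucleophilic 7. On prolonged heating, 1,5-hydrogen shifts in 9 followed by loss of HBr would erode the substitution pattern.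
- Fallback: it sets out from 6 and returns at 11. The 2π partner is changed to di-tert-butoxyethyne, an ynediether at the alkyne oxidation level with a much higher-lying HOMO than 7. It is combined with 6 in CH2Cl2 at about room temperature, since the ynediether loses 2-methylpropene when heated. Cycloaddition and loss of SO2 give the already aromatic bis(2,3-dibromo-4,5-di-tert-butoxybenzyl) ether F1, with no dehydrogenation needed. Brief treatment with CF3CO2H in CH2Cl2 at 0 °C, with anisole as cation trap, removes the four tert-butyl groups and gives 11, so steps 6 and 7 fall away.

**Step 4.**
- What may go wrong: oxygen transfer to the two deactivated sulfur atoms may be incomplete, or 6 may be lost by self-cycloaddition while it is concentrated.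
- Fallback: it sets out from 5 and returns at 9 by way of 8. Instead of the dioxide, the far more reactive thiophene S-monoxide is generated and trapped in one flask. mCPBA (one equivalent per sulfur) with BF3·OEt2 in CH2Cl2 at −20 °C, in the presence of excess 7, should stop the oxidation at the sulfoxide, which adds 7 to give the sulfoxide-bridged bis-cycloadduct F2. A second, easy oxidation at the now non-aromatic bridging sulfur (mCPBA, rt) leads to 8, which loses SO2 on gentle warming to give 9. The route continues with step 6.

**Step 6.**
- What may go wrong: ionisation or elimination at an allylic carbonate C–O bond may compete with slow hydride abstraction from the electron-poor diene, leading to loss of one oxygen per ring.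
- Fallback: it sets out from 9 and returns at 11. Transesterification with K2CO3 (cat.) in MeOH at 0 °C frees bis[(5,6-dibromo-3,4-dihydroxycyclohexa-1,5-dien-1-yl)methyl] ether F3. Base is used because the cis-diol dehydrates under acid. Oxidation of one allylic carbinol per ring with MnO2 in EtOAc gives a 6-hydroxycyclohexa-2,4-dienone, the keto tautomer of the catechol, which enolises at once. A wash with aqueous Na2S2O4 returns any o-quinone from over-oxidation, giving 11. Aromatisation then rests on alcohol oxidation and tautomerisation, not on hydride abstraction from carbon.

**Step 3.**
- What may go wrong: the reduction may stall at the silyl ether of the carbinol because the electron-poor aldehyde is slow to form the oxocarbenium ion, giving alcohol instead of ether after work-up.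
- Fallback: it sets out from 4 and returns at 5. NaBH4 in MeOH reduces 4 to (4,5-dibromothiophen-3-yl)methanol F4. Half of it is converted with PBr3 in CH2Cl2 into 2,3-dibromo-4-(bromomethyl)thiophene F5. Williamson etherification of the sodium alkoxide of F4 (NaH, THF, 0 °C to rt) with F5 gives 5. This is two steps longer.

## Further compounds

F1 | step 5 | bis(2,3-dibromo-4,5-di-tert-butoxybenzyl) ether | CC(C)(C)Oc1cc(COCc2cc(OC(C)(C)C)c(OC(C)(C)C)c(Br)c2Br)c(Br)c(Br)c1OC(C)(C)C
F2 | step 4 | bis{[1,6-dibromo-2,3-(carbonyldioxy)-7-oxo-7-thiabicyclo[2.2.1]hept-5-en-5-yl]methyl} ether (carbonate endo, sulfinyl oxygen on the side of the carbonate-bearing bridge, one diastereomer drawn) | O=C1O[C@H]2[C@@H](O1)[C@@]3(Br)C(Br)=C(COCC4=C(Br)[C@]5(Br)[C@@H]6OC(=O)O[C@@H]6[C@H]4[S@]5=O)[C@@H]2[S@]3=O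
F3 | step 6 | bis[(5,6-dibromo-3,4-dihydroxycyclohexa-1,5-dien-1-yl)methyl] ether (cis-diols, one diastereomer drawn) | O[C@H]1C=C(COCC2=C[C@@H](O)[C@@H](O)C(Br)=C2Br)C(Br)=C(Br)[C@H]1O
F4 | step 3 | (4,5-dibromothiophen-3-yl)methanol | OCc1csc(Br)c1Br
F5 | step 3 | 2,3-dibromo-4-(bromomethyl)thiophene | BrCc1csc(Br)c1Br
A1 | alternative 1 | 2-bromo-6-iodo-3,4-dimethoxyphenyl trifluoromethanesulfonate | COc1cc(I)c(OS(=O)(=O)C(F)(F)F)c(Br)c1OC
A2 | alternative 1 | 3-bromo-4,5-dimethoxybenzyne | COC1=CC#CC(Br)=C1OC
A3 | alternative 1 | [(isopropoxy)dimethylsilyl]methylmagnesium chloride | CC(C)O[Si](C)(C)C[Mg]Cl
A4 | alternative 1 | (2,3-dibromo-4,5-dimethoxybenzyl)(isopropoxy)dimethylsilane | COc1cc(C[Si](C)(C)OC(C)C)c(Br)c(Br)c1OC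
A5 | alternative 1 | (2,3-dibromo-4,5-dimethoxyphenyl)methanol | COc1cc(CO)c(Br)c(Br)c1OC
A6 | alternative 1 | bis(2,3-dibromo-4,5-dimethoxybenzyl) ether | COc1cc(COCc2cc(OC)c(OC)c(Br)c2Br)c(Br)c(Br)c1OC
A7 | alternative 2 | 1,2-dibromobenzene | Brc1ccccc1Br
A8 | alternative 2 | (1S,2S)-3,4-dibromocyclohexa-3,5-diene-1,2-diol | O[C@H]1C=CC(Br)=C(Br)[C@H]1O
A9 | alternative 2 | 3,4-dibromobenzene-1,2-diol | Oc1ccc(Br)c(Br)c1O
A10 | alternative 3 | bis(4-hydroxy-3-methoxybenzyl) ether | COc1cc(COCc2ccc(O)c(OC)c2)ccc1O
A11 | alternative 3 | bis(2,3-dibromo-4-hydroxy-5-methoxybenzyl) ether | COc1cc(COCc2cc(OC)c(O)c(Br)c2Br)c(Br)c(Br)c1O
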